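**Plan**
1. Retrosynthetic cuts: (a) the bond between the ketone carbon and C5 of the chromene (aryllithium plus aldehyde, then oxidation); (b) the C2–C3 bond of the pyran ring; (c) the ethynyl C≡C, the two ether O–C bonds and the formyl C–C bond, back to 5-bromoresorcinol and 2-hydroxy-4,6-dimethoxybenzaldehyde.
2. Enabling feature: C2 of the pyran ring carries the ring oxygen O1 and two methyl groups, so with one more hydrogen it is the methine of an aryl isopropyl ether. C3=C4 with one hydrogen fewer is an ethynyl group on C4a. O1 and C4 sit on the adjacent benzene carbons C8a and C4a, which holds the methine C–H 1,5 to C4. A redox-neutral 1,5-hydride shift followed by C3-to-C2 bonding should therefore turn an ortho-ethynyl aryl isopropyl ether into the 2,2-dimethyl-2H-pyran ring with no atom lost and no helper group to remove.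
3. Forward order: the ring B arene is dressed first (formylation, MOM on the para hydroxyl, isopropyl on the chelated ortho hydroxyl, aldehyde to alkyne). The pyran ring, the only ring made, is then closed. Bromine–lithium exchange joins the chromene to the ring A aldehyde, oxidation gives the benzophenone, and acid removes both MOM groups.
4. Stereochemistry: the target has no stereocentre. The C3=C4 alkene is cis by ring constraint. The carbinol centre of 12 is racemic and is erased by oxidation.

Key step: step 5

**Step 1**
Reactants: 1 5-bromobenzene-1,3-diol (5-bromoresorcinol)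
Product: 3 2-bromo-4,6-dihydroxybenzaldehyde, via aryl iminium chloride 2 (not isolated)
Conditions: POCl3, DMF, MeCN, 0 °C to rt; then H2O, 50 °C
Reagents that add atoms: N,N-dimethylformamide, CN(C)C=O (formyl carbon); water, O (carbonyl oxygen)
Why: Vilsmeier–Haack formylation, in which the chloroiminium ion should attack the ring carbon that is para to one hydroxyl and ortho to the other (next to bromine), as in resorcinol and orcinol, and the iminium salt 2 is hydrolysed on warming with water.

**Step 2**
Reactants: 3 2-bromo-4,6-dihydroxybenzaldehyde
Product: 4 2-bromo-6-hydroxy-4-(methoxymethoxy)benzaldehyde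
Conditions: MOMCl (1.05 equiv), K2CO3, acetone, 0 °C to rt
Reagents that add atoms: chloromethyl methyl ether (MOMCl), COCCl
Why: Williamson-type O-alkylation, selective because the 4-hydroxyl (para to the aldehyde) is the more acidic and free one while the 6-hydroxyl is held in a hydrogen bond to the formyl oxygen.

**Step 3**
Reactants: 4 2-bromo-6-hydroxy-4-(methoxymethoxy)benzaldehyde
Product: 5 2-bromo-4-(methoxymethoxy)-6-(propan-2-yloxy)benzaldehyde
Conditions: 2-iodopropane (3 equiv), K2CO3, DMF, 60 °C
Reagents that add atoms: 2-iodopropane, CC(C)I
Why: Williamson ether synthesis on the chelated phenol, which needs the polar solvent and gentle heating, with excess iodide to cover loss by elimination.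

**Step 4**
Reactants: 5 2-bromo-4-(methoxymethoxy)-6-(propan-2-yloxy)benzaldehyde
Product: 6 1-bromo-2-ethynyl-5-(methoxymethoxy)-3-(propan-2-yloxy)benzene
Conditions: dimethyl (1-diazo-2-oxopropyl)phosphonate, K2CO3, MeOH, 0 °C to rt
Reagents that add atoms: dimethyl (1-diazo-2-oxopropyl)phosphonate (Ohira–Bestmann reagent), COP(=O)(OC)C(=[N+]=[N-])C(C)=O
Why: Seyferth–Gilbert homologation in the Ohira–Bestmann variant should convert the aldehyde into the terminal alkyne under mild base that leaves the aryl bromide, the MOM acetal and the isopropyl ether untouched.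

**Step 5**
Reactants: 6 1-bromo-2-ethynyl-5-(methoxymethoxy)-3-(propan-2-yloxy)benzene
Product: 8 5-bromo-7-(methoxymethoxy)-2,2-dimethyl-2H-chromene, via alkenylplatinate oxocarbenium zwitterion 7 (not isolated)
Conditions: PtI4 (10 mol %), 4 Å MS, MeCN, 100 °C (sealed tube)
Reagents that add atoms: none
Why: Proposed new method: PtI4 coordinates the terminal alkyne of 6 and turns its internal, aryl-bearing carbon (the future C4) into a hydride acceptor; the methine C–H of the ortho isopropoxy group lies 1,5 to this carbon and should transfer hydride through a six-membered transition state to give zwitterion 7, a 2-aryloxyprop-2-yl oxocarbenium ion paired with a (Z)-alkenylplatinate at the former terminal carbon (the future C3), whose C–Pt carbon then adds to the oxocarbenium carbon with release of PtI4 to form the C3–C2 bond. The closest known reaction types are the PtI4- or gold-catalysed 1,5-hydride shift/cyclization of terminal alkynes tethered to an ether α-C–H bond, the PtCl2-catalysed cycloisomerization of 1-alkyl-2-ethynylbenzenes to indenes, and the Lewis-acid-catalysed hydride shift/cyclization of ortho-alkoxybenzylidene malonates to chromans, which makes the same C2–C3 bond; new here is an aryl isopropyl ether as hydride donor toward a non-polarized arylalkyne, giving a 2H-chromene directly. The pyran ring closes in a 6-endo-trig mode (the C=O+ bond lies inside the forming ring), and because hydride and platinum add anti across the alkyne, platinum stands cis to the arene, which is the geometry the ring alkene C3=C4 requires. No stereocentre is formed, since C2 carries two methyl groups. The step needs hydride transfer to win over 5-endo attack of the ether oxygen on the alkyne (benzofuran formation with loss of propene), over alkyne hydration and over cleavage of the MOM acetal: the terminal alkyne places positive charge on the internal carbon that the hydride can reach, the tertiary C–H gives an oxocarbenium ion stabilized by oxygen and two methyl groups, the flanking bromine is not nucleophilic, the MOM group is meta to the alkyne and out of reach, and molecular sieves keep water out.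

**Step 6**
Reactants: 9 2-hydroxy-4,6-dimethoxybenzaldehyde
Product: 10 2,4-dimethoxy-6-(methoxymethoxy)benzaldehyde
Conditions: NaH, DMF, 0 °C; then MOMCl, 0 °C to rt
Reagents that add atoms: chloromethyl methyl ether (MOMCl), COCCl
Why: the chelated phenol is deprotonated irreversibly by NaH and the phenoxide is O-alkylated by MOMCl (Williamson-type), the aldehyde having no enolizable hydrogen.

**Step 7**
Reactants: 8 5-bromo-7-(methoxymethoxy)-2,2-dimethyl-2H-chromene; 10 2,4-dimethoxy-6-(methoxymethoxy)benzaldehyde
Product: 12 [2,4-dimethoxy-6-(methoxymethoxy)phenyl][7-(methoxymethoxy)-2,2-dimethyl-2H-chromen-5-yl]methanol (racemic), via chromen-5-yllithium 11 (not isolated)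
Conditions: n-BuLi, THF, −78 °C; then 10, −78 to 0 °C; then H2O
Reagents that add atoms: none
Why: bromine–lithium exchange at −78 °C is faster than any ring deprotonation, and 1,2-addition of the aryllithium to the non-enolizable aldehyde should give the diarylmethanol as a racemate whose stereocentre is removed in step 8.

**Step 8**
Reactants: 12 [2,4-dimethoxy-6-(methoxymethoxy)phenyl][7-(methoxymethoxy)-2,2-dimethyl-2H-chromen-5-yl]methanol
Product: 13 [2,4-dimethoxy-6-(methoxymethoxy)phenyl][7-(methoxymethoxy)-2,2-dimethyl-2H-chromen-5-yl]methanone
Conditions: Dess–Martin periodinane, pyridine, CH2Cl2, 0 °C to rt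
Reagents that add atoms: none
Why: Dess–Martin oxidation of the doubly benzylic secondary alcohol under buffered, non-acidic conditions should spare the MOM acetals and the chromene alkene.

**Step 9**
Reactants: 13 [2,4-dimethoxy-6-(methoxymethoxy)phenyl][7-(methoxymethoxy)-2,2-dimethyl-2H-chromen-5-yl]methanone
Product: 14 (2-hydroxy-4,6-dimethoxyphenyl)(7-hydroxy-2,2-dimethyl-2H-chromen-5-yl)methanone (target)
Conditions: HCl (1.25 M in MeOH), MeOH/THF, 40 °C
Reagents that add atoms: none
Why: acid-catalysed acetal exchange with methanol should remove both MOM groups (the one ortho to the ketone first, helped by chelation) under dilute conditions that 2,2-dimethylchromenes, aryl methyl ethers and the diaryl ketone tolerate.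

**Compound list**
1 | 5-bromobenzene-1,3-diol (5-bromoresorcinol) | Oc1cc(O)cc(Br)c1 | starting material
2 | N-[(2-bromo-4,6-dihydroxyphenyl)methylidene]-N-methylmethanaminium chloride (aryl iminium chloride) | C[N+](C)=Cc1c(O)cc(O)cc1Br.[Cl-] | intermediate (not isolated)
3 | 2-bromo-4,6-dihydroxybenzaldehyde | O=Cc1c(O)cc(O)cc1Br | intermediate
4 | 2-bromo-6-hydroxy-4-(methoxymethoxy)benzaldehyde | O=Cc1c(O)cc(OCOC)cc1Br | intermediate
5 | 2-bromo-4-(methoxymethoxy)-6-(propan-2-yloxy)benzaldehyde | O=Cc1c(OC(C)C)cc(OCOC)cc1Br | intermediate
6 | 1-bromo-2-ethynyl-5-(methoxymethoxy)-3-(propan-2-yloxy)benzene | C#Cc1c(OC(C)C)cc(OCOC)cc1Br | intermediate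
7 | (Z)-2-[2-bromo-4-(methoxymethoxy)-6-(propan-2-ylideneoxonio)phenyl]ethenyl tetraiodoplatinate (alkenylplatinate oxocarbenium zwitterion) | COCOc1cc(Br)c(/C=C\[Pt-](I)(I)(I)I)c([O+]=C(C)C)c1 | intermediate (not isolated)
8 | 5-bromo-7-(methoxymethoxy)-2,2-dimethyl-2H-chromene | COCOc1cc(Br)c2C=CC(C)(C)Oc2c1 | intermediate
9 | 2-hydroxy-4,6-dimethoxybenzaldehyde | COc1cc(O)c(C=O)c(OC)c1 | starting material
10 | 2,4-dimethoxy-6-(methoxymethoxy)benzaldehyde | COCOc1cc(OC)cc(OC)c1C=O | intermediate
11 | [7-(methoxymethoxy)-2,2-dimethyl-2H-chromen-5-yl]lithium | [Li]c1cc(OCOC)cc2OC(C)(C)C=Cc12 | intermediate (not isolated)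
12 | [2,4-dimethoxy-6-(methoxymethoxy)phenyl][7-(methoxymethoxy)-2,2-dimethyl-2H-chromen-5-yl]methanol (racemic) | COCOc1cc(OC)cc(OC)c1C(O)c1cc(OCOC)cc2OC(C)(C)C=Cc12 | intermediate
13 | [2,4-dimethoxy-6-(methoxymethoxy)phenyl][7-(methoxymethoxy)-2,2-dimethyl-2H-chromen-5-yl]methanone | COCOc1cc(OC)cc(OC)c1C(=O)c1cc(OCOC)cc2OC(C)(C)C=Cc12 | intermediate
14 | (2-hydroxy-4,6-dimethoxyphenyl)(7-hydroxy-2,2-dimethyl-2H-chromen-5-yl)methanone | COc1cc(O)c(C(=O)c2cc(O)cc3c2C=CC(C)(C)O3)c(OC)c1 | target

**Step count**
Total steps: 9. Longest linear sequence: 8 (steps 1–5, 7, 8, 9); step 6 is a one-step side branch.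

**Steps most likely to fail**

Step 5 (proposed new method). The hydride transfer from an aryl ether C–H may be too slow. Oxygen attack on the activated alkyne with loss of the isopropyl group, alkyne hydration or alkyne oligomerization could then consume the substrate. The fallback uses known chemistry and sets out from 4. Addition of 2-methylprop-1-enylmagnesium bromide (2.5 equiv, THF, 0 °C) to the salicylaldehyde should give 3-bromo-2-(1-hydroxy-3-methylbut-2-en-1-yl)-5-(methoxymethoxy)phenol F1. Warming F1 in toluene with a trace of pyridinium p-toluenesulfonate should expel water to give the ortho-quinone methide 5-bromo-3-(methoxymethoxy)-6-(3-methylbut-2-en-1-ylidene)cyclohexa-2,4-dien-1-one F2, which closes by oxa-6π electrocyclization. The fallback comes back to the route at 8, so steps 3 to 5 are not needed.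

Step 1. Formylation of the free resorcinol may occur between the two hydroxyls, twice, or on oxygen, and the isomers may be hard to separate. The fallback sets out from 1. Both hydroxyls are methylated (MeI, K2CO3, acetone) to 1-bromo-3,5-dimethoxybenzene F3. Vilsmeier–Haack formylation of the ether (POCl3, DMF, 90 °C), where attack next to bromine and para to methoxy is established, should give 2-bromo-4,6-dimethoxybenzaldehyde F4. Cleavage of both methyl ethers with BBr3 (CH2Cl2, −78 °C to rt) comes back to the route at 3.

Step 4. Addition of the diazophosphonate anion to the hindered, electron-rich aldehyde may be slow, so that methanolysis and decomposition of the reagent outrun the homologation. The fallback sets out from 5. Wittig chloromethylenation with the ylide from (chloromethyl)triphenylphosphonium chloride and KOtBu (THF, 0 °C) should give 1-bromo-2-(2-chloroethenyl)-5-(methoxymethoxy)-3-(propan-2-yloxy)benzene F5 as an E/Z mixture, both isomers being usable. Dehydrochlorination with KOtBu (3 equiv, DMSO, rt), a base that does not exchange the aryl bromide, comes back to the route at 6.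

**Further compounds**
F1 | step 5 | 3-bromo-2-(1-hydroxy-3-methylbut-2-en-1-yl)-5-(methoxymethoxy)phenol (racemic) | CC(C)=CC(O)c1c(O)cc(OCOC)cc1Br
F2 | step 5 | 5-bromo-3-(methoxymethoxy)-6-(3-methylbut-2-en-1-ylidene)cyclohexa-2,4-dien-1-one (transient, alkene geometry not fixed) | CC(C)=CC=C1C(Br)=CC(OCOC)=CC1=O
F3 | step 1 | 1-bromo-3,5-dimethoxybenzene | COc1cc(OC)cc(Br)c1
F4 | step 1 | 2-bromo-4,6-dimethoxybenzaldehyde | COc1cc(OC)c(C=O)c(Br)c1
F5 | step 4 | 1-bromo-2-(2-chloroethenyl)-5-(methoxymethoxy)-3-(propan-2-yloxy)benzene (E/Z mixture) | ClC=Cc1c(OC(C)C)cc(OCOC)cc1Br
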